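Read the earlier flasks at 26 min, the time asked of Thursday's flask, and write each as a power of ten: let L be the log10 of c(product) over the charge less c(product). Sunday's run stands at L = 0.855, Tuesday's at 1.18.

| setting | Sunday's | Tuesday's | Thursday's |
|---|---|---|---|
| starting material | 0.400 M | 0.600 M | 0.830 M |
| time |  |  | 26 min |

- Sunday's run (time / min: [product] / M): 1.0: 0; 1.6: 0.002; 2.6: 0.003; 4.1: 0.003; 6.5: 0.014; 10: 0.039; 16: 0.133; 26: 0.351
- Tuesday's run (time / min: [product] / M): 1.0: 0; 1.6: 0.002; 2.6: 0.008; 4.1: 0.008; 6.5: 0.012; 10: 0.064; 16: 0.252; 26: 0.563

(scatter of a reading: 0.003 M)

- order of the initial rate in [starting material], near the charge of the Sunday's run, the rate being that where two percent of its starting material are product (one fixed amount of product, the same in the runs compared)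
- product in the Thursday's run at 26 min, as a share of the starting material charged

- Overall: starting material -> product.
- Constant volume, constant temperature.
- Bound and free are read together.
- An order is taken over about fifteen percent of the charge, up and down.

Between 16 min and 26 min, Tuesday's L rises at 0.132 min⁻¹; call this rise of L per minute the climb g. For a floor, take Thursday's L no lower than Tuesday's, since Tuesday's larger charge stood ahead of Sunday's; that gives 93.8%. For a ceiling, turn the gain from Sunday to Tuesday into a lead of 2.47 min at climb g, then scale it by the logarithm of the charge step, which is smaller for Thursday. The lead becomes 1.98 min, so L reaches 1.44, or 96.5%.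

The forecast says 96.3%, within 93% to 98.5%, "continuing the 88, 94 trend", which lies inside this bracket, close to its ceiling. It puts the order at 0.5, within 0.1 to 1.

Thursday's flask gives 95.5%, with L = 1.33, a lead of 1.10 min at climb g, and the order near Sunday's charge is 0.43.

    starting material ⇌ intermediate (0.09360 min⁻¹, 0.03546 min⁻¹)
    intermediate → product (0.06900 min⁻¹)
    starting material + product → 2 product (2.340 M⁻¹ min⁻¹)
    2 starting material ⇌ idle substrate dimer, settled at all times (23.00 M⁻¹)

With two percent of Sunday's charge turned, Tuesday's run made product at 0.0042 M min⁻¹ against 0.0035 M min⁻¹ in Sunday's run, through the intermediate and through the step of starting material on product (autocatalysis), while the idle substrate dimer stayed in fast balance with starting material. Later in Tuesday's run that step ran with starting material and product both present: from a quarter to half of the charge L rises by 0.477, which at climb g takes 3.61 min, and Tuesday's run took 3.64 min, Sunday's run 4.44 min.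

The data were computed with made-up constants; scatter was added.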